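## Analysis of the target

Target 22 is 2-hydroxy-4-methoxy-6-(2-oxotridecyl)benzoic acid, a single benzene ring with no stereocentre. C1 carries the carboxyl group, C2 a free hydroxyl, C4 a methoxy group and C6 the arm ArCH2–CO–C11H23, so that C3 and C5 are the only ring CH positions. The two oxygens are meta to each other and must be told apart, one as a phenol and one as a methyl ether. The carboxyl group sits in the most crowded position, between the hydroxyl and the arm, on an electron-rich ring, so the acid loses CO2 easily in hot acid. The side-chain ketone can close onto the carboxyl group to a lactol and dehydrate to an isocoumarin, and its benzylic CH2 is doubly activated and enolizes readily. The difficulty is therefore one of regiochemistry and functional-group timing, not of stereochemistry. The plan rests on one feature: C4 lies between the two unsubstituted carbons C3 and C5, and the C2 oxygen, the C4 oxygen and the C6 arm form a 1,3,5 pattern, so the ring can be assembled from a five-carbon enyne (C3, C2, C1, C6, C5) and one molecule of carbon monoxide (C4). C1–H is then left as the one position ortho to the hydroxyl and para to the methoxy group, where the carboxyl carbon can be introduced late.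

## Retrosynthetic reasoning

**22 to 21.** No skeletal bond is cut; the side-chain ketone of 22 is traced to the dioxolane of ketal acid 21. The ketone is kept masked to the end because a 2-oxoalkyl group next to an aldehyde or acid on the same ring invites aldol closure, lactol formation and dehydration. As a ketal the arm is inert to organomagnesium reagents, hydride, base and the rhodium catalyst. The forward step must hydrolyse the ketal in cold dilute aqueous acid so that the open keto acid is isolated.

**21 to 20 to 18.** The bond from C1 to the carboxyl carbon is cut. The carbon is introduced as a formyl group (salicylaldehyde 20) and then oxidized. C1 is chosen because in phenol 18 it is the only carbon that is ortho to the hydroxyl and para to the methoxy group, so a phenoxide-directed formylation has an electronic reason to go there. What is gained is a ring precursor, 18, that is a plain 1,3,5-trisubstituted arene.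

**18 to 17 to 16.** Only O–C bonds are cut here: the methyl ether and the pivalate. In monopivalate 16 the C4 oxygen is a free phenol and the C2 oxygen is acylated, so methylation (17) and then removal of the ester (18) place the methyl group on the correct oxygen without any selectivity problem.

**16 to 11 + 12.** The ring bonds C3–C4 and C4–C5 are cut and C4 is taken out as carbon monoxide 12. This opens the arene to acyclic enyne pivalate 11. The cut is made here because C4 is the only ring carbon flanked by two CH groups, so removing it leaves a linear five-carbon chain with terminal alkyne and alkene ends. The substitution pattern of the ring is then fixed by the connectivity of an open-chain compound and not by aromatic substitution. The forward reaction has to shift the ester from the carbinol carbon to the neighbouring alkyne carbon, take up 12 at the former alkyne terminus and close the six-membered ring onto the alkene CH2.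

**11 to 9 + 10, and 9 to 7 + 8.** The ester C–O bond of 11 leads to enynol 9 and pivaloyl chloride 10. The bond between the carbinol carbon and the alkyne of 9 leads to enal 7 and ethynylmagnesium bromide 8. Both forward steps are standard, and the new centre need not be controlled because it becomes aromatic C1.

**7 to 6.** The exocyclic C=CH2 bond of 7 is cut, leaving saturated aldehyde 6 and a one-carbon aldehyde electrophile. This places the arm on the internal alkene carbon, which is the carbon that becomes C6.

**6 to 5 to 4 to 2 + 3 (from 1).** Aldehyde 6 comes from ester 5 by partial reduction, 5 from keto ester 4 by ketalization, and 4 from the C–C bond between the ketone carbon and the undecyl chain. The 1,4-dicarbonyl pattern of 4 points to a four-carbon diacid building block that is differentiated at its two ends, so acid chloride 2 and Grignard reagent 3, made from 1-bromoundecane 1, are the building blocks.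

## Alternatives that were turned down

Alternative 1: pyranone to resorcylate.
- Disconnection: the ring bond C2–C3 is cut and the arene is traced to methyl 6-methyl-2-oxo-4-[(2-undecyl-1,3-dioxolan-2-yl)methyl]-2H-pyran-3-carboxylate A2. In A2 the carbons C3, C4, C5 and C6 become ring carbons C1, C6, C5 and C4, and the 6-methyl group becomes C3.
- Forward key step: NaOMe in methanol adds to the lactone carbonyl of A2 and opens it to an alkylidenemalonate carrying a methyl ketone. The methyl-derived enolate attacks the ester cis to it in a Claisen-type closure, and the product aromatizes to methyl 2,4-dihydroxy-6-[(2-undecyl-1,3-dioxolan-2-yl)methyl]benzoate A1.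
- In favour: the carboxyl carbon is on the ring from the start, so there is no late functionalization of crowded C1, no transition metal and no pressure vessel. The 4-hydroxyl of A1 can be methylated selectively because the 2-hydroxyl is held in a hydrogen bond to the ester.
- Against: A1 is a methyl ester flanked by a hydroxyl and a branched arm. Its saponification needs hot hydroxide, and the electron-rich acid must then survive acidification. The methylene of the arm in the ring-opened malonate is a second, vinylogous acidic site, so deconjugation or closure through the wrong carbon can compete. A2 is not commercial and would take several steps to build with the ketal in place.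
- Comparison: on the placement of the carboxyl carbon this plan is stronger, and its length would be similar. The chosen strategy offers instead a ring closure whose regiochemistry cannot vary, oxygens differentiated by the mechanism, and an acid made by oxidation that never has to be freed from a hindered ester.

Alternative 2: carboxylate-directed C–H acylmethylation.
- Disconnection: the bond from C6 to the benzylic carbon is cut, together with a lactone C–O bond added in the retrosynthetic sense. This leads to 2,4-dimethoxybenzoic acid A4 and the sulfoxonium ylide 1-[dimethyl(oxo)-λ6-sulfanylidene]tridecan-2-one A5.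
- Forward key step: a cationic pentamethylcyclopentadienyl complex of trivalent rhodium ([Cp*RhCl2]2 activated by AgSbF6) metalates the only ortho C–H bond of A4 under direction of the carboxylate. Ylide A5 is taken up as a carbene equivalent with loss of its sulfoxide, and the ortho-(2-oxoalkyl)benzoic acid closes to 6,8-dimethoxy-3-undecyl-1H-isochromen-1-one A3.
- In favour: it is by far the shortest plan. The arene A4 is bought with the carboxyl group and both oxygens in place, C6–H is the only position the carboxylate can direct to, and A3 is two steps from purchased materials, since A5 is one step from a lauric acid derivative. The ether at C8 of A3, peri to the carbonyl, can be cleaved selectively with a chelating boron halide.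
- Against: A3 is the lactonized, dehydrated form of the target, so the synthesis would end with hydroxide opening of an enol lactone and isolation of the open keto acid from base. The carbene transfer from A5 also has to compete with protodecarboxylation of a dialkoxybenzoic acid under hot Lewis-acidic conditions and with O–H insertion into the acid.
- Comparison: in step economy (about four steps against twelve) and in the regiochemistry of the carboxyl group this alternative is clearly stronger. The chosen strategy offers an end-game in which the target is released from ketal acid 21 under mild acid without passing through the isocoumarin, oxygen differentiation without a demethylation, and a de novo ring synthesis in which the arm is varied simply through the Grignard reagent of step 1.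

Alternative 3: dioxinone-masked tetraketide.
- Disconnection: the ring bond C1–C6 is cut, which unfolds the arene into a polyketide chain masked at its acid end as a dioxinone: 6-[2,4-dioxo-5-(2-undecyl-1,3-dioxolan-2-yl)pentyl]-2,2-dimethyl-4H-1,3-dioxin-4-one A7.
- Forward key step: Et3N enolizes A7, the nucleophilic C5 of the dioxinone adds to the chain ketone furthest from it in an intramolecular aldol reaction, and loss of water aromatizes the ring to 7-hydroxy-2,2-dimethyl-5-[(2-undecyl-1,3-dioxolan-2-yl)methyl]-4H-1,3-benzodioxin-4-one A6.
- In favour: the folding mirrors the biosynthesis, all ring carbons including the carboxyl carbon are present, and the closure runs at room temperature without a metal. In A6 the C2 oxygen is tied up with the carboxyl group in the acetonide while the C4 oxygen is free, so the oxygens are differentiated as well as in the chosen route.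
- Against: A7 is a 1,3,5-tricarbonyl compound with a ketal beta to the ketone that must be attacked. Under base the activated methylene next to the ketal can expel a ketal oxygen (E1cB opening of the dioxolane). Making A7 by C-acylation of a dioxinone dianion needs an activated beta-keto acid ketal that is itself prone to self-condensation. Opening the methylated benzodioxinone to the free acid needs hot hydroxide on a compound that decarboxylates easily.
- Comparison: this plan would be somewhat shorter and is stronger on the carboxyl group. The chosen strategy offers robust, non-enolic intermediates up to the ring-forming step and keeps the salicylic acid and the benzylic ketone out of the sequence until the last two steps.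

Key step: step 7

Remark: the target is taken as the open keto acid drawn; it has no stereocentre, so the carbinol centre of 9 and 11 is carried as the racemate and is erased in step 7.

## Route

Step 1
Reactants: 1 1-bromoundecane; 2 methyl 4-chloro-4-oxobutanoate
Product: 4 methyl 4-oxopentadecanoate, via undecylmagnesium bromide 3 (not isolated)
Conditions: Mg, THF, reflux; then added to 2, Fe(acac)3 (3 mol %), THF, −78 °C
Reagents that add atoms: none
Why: Magnesium insertion gives Grignard reagent 3, and the Fe(acac)3-catalysed acylation of a Grignard reagent by an acid chloride is far faster at −78 °C than addition to the methyl ester or to the ketone formed, so mono-acylation to the 1,4-keto ester is expected.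

Step 2
Reactants: 4 methyl 4-oxopentadecanoate
Product: 5 methyl 3-(2-undecyl-1,3-dioxolan-2-yl)propanoate
Conditions: HOCH2CH2OH, p-TsOH·H2O (cat.), toluene, reflux, Dean–Stark
Reagents that add atoms: ethane-1,2-diol, OCCO
Why: Acid-catalysed ketalization with azeotropic removal of water; the unhindered dialkyl ketone closes readily to the dioxolane, and any ester exchange with the diol is harmless because the next step reduces the ester.

Step 3
Reactants: 5 methyl 3-(2-undecyl-1,3-dioxolan-2-yl)propanoate
Product: 6 3-(2-undecyl-1,3-dioxolan-2-yl)propanal
Conditions: i-Bu2AlH (1.1 equiv), CH2Cl2, −78 °C; then MeOH, aq. KNaC4H4O6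
Reagents that add atoms: none
Why: Partial reduction of a methyl ester with i-Bu2AlH; the tetrahedral aluminium hemiacetal is stable in the cold and collapses to the aldehyde only on quench, and the ketal is inert to hydride.

Step 4
Reactants: 6 3-(2-undecyl-1,3-dioxolan-2-yl)propanal
Product: 7 2-[(2-undecyl-1,3-dioxolan-2-yl)methyl]prop-2-enal
Conditions: 37 % aq. CH2O, pyrrolidine (10 mol %), EtCO2H (10 mol %), i-PrOH, 45 °C
Reagents that add atoms: formaldehyde, C=O
Why: Organocatalytic alpha-methylenation of an aldehyde (Mannich condensation through the pyrrolidine enamine, then elimination of the amine); the aldehyde has a single enolizable CH2, and the buffered amine/acid pair is too weak to open the dioxolane.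

Step 5
Reactants: 7 2-[(2-undecyl-1,3-dioxolan-2-yl)methyl]prop-2-enal; 8 ethynylmagnesium bromide
Product: 9 2-[(2-undecyl-1,3-dioxolan-2-yl)methyl]pent-1-en-4-yn-3-ol (racemic)
Conditions: THF, −78 to 0 °C; then sat. aq. NH4Cl
Reagents that add atoms: none
Why: 1,2-Addition of an alkynyl Grignard reagent to an alpha-substituted enal; the hard acetylide attacks the carbonyl and not the conjugate position, and the racemic carbinol centre is irrelevant because it becomes aromatic C1.

Step 6
Reactants: 9 2-[(2-undecyl-1,3-dioxolan-2-yl)methyl]pent-1-en-4-yn-3-ol (racemic); 10 pivaloyl chloride
Product: 11 2-[(2-undecyl-1,3-dioxolan-2-yl)methyl]pent-1-en-4-yn-3-yl 2,2-dimethylpropanoate (racemic)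
Conditions: Et3N, DMAP (cat.), CH2Cl2, 0 °C to rt
Reagents that add atoms: none
Why: DMAP-catalysed acylation of a secondary alcohol by an acid chloride; the pivalate is chosen because it migrates cleanly in step 7 and later resists acyl transfer during the methylation.

Step 7
Reactants: 11 2-[(2-undecyl-1,3-dioxolan-2-yl)methyl]pent-1-en-4-yn-3-yl 2,2-dimethylpropanoate (racemic); 12 carbon monoxide
Product: 16 3-hydroxy-5-[(2-undecyl-1,3-dioxolan-2-yl)methyl]phenyl 2,2-dimethylpropanoate, via rhodium vinylcarbene 13 (not isolated), via dienylketene 14 (not isolated), via cyclohexadienone tautomer 15 (not isolated)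
Conditions: [RhCl(CO)2]2 (5 mol %), CO (50–80 atm), CH2Cl2, 80 °C, autoclave
Reagents that add atoms: none
Why: Monovalent rhodium coordinates the terminal alkyne of 11, the pivalate carbonyl oxygen attacks the internal alkyne carbon and the propargylic C–O bond breaks, which moves the ester by one carbon and leaves rhodium vinylcarbene 13. Migratory insertion of CO into the carbene forms the C3–C4 bond and gives dienylketene 14, in which the ketene carbon and the terminal methylene are cis across the enol ester double bond. The six-membered ring closes by a thermal six-electron electrocyclization of 14 (or, equivalently, by reductive elimination from a rhodacycle), which forms the C4–C5 bond and gives cyclohexadienone 15, and enolization of 15 gives phenol 16. The closest known reaction type is the rhodium-catalysed carbonylative (5+1) benzannulation of 3-acyloxy-1,4-enynes to resorcinol monoesters. No stereocentre is formed, and the racemic carbinol centre of 11 is destroyed when it becomes aromatic C1. The step needs a 1,2- and not a 1,3-acyloxy shift, which the unsubstituted alkyne terminus secures because the carbene then forms at the unhindered terminal carbon, and it needs CO capture to outrun cyclization of the carbene onto the alkene, which the CO pressure secures. The position of the arm is fixed by connectivity, since it is attached to the internal alkene carbon, which can only become C6, meta to both oxygens. The oxygen derived from CO emerges as a free phenol and the migrated one as a pivalate, so the two are differentiated without a separate protecting step.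

Step 8
Reactants: 16 3-hydroxy-5-[(2-undecyl-1,3-dioxolan-2-yl)methyl]phenyl 2,2-dimethylpropanoate
Product: 17 3-methoxy-5-[(2-undecyl-1,3-dioxolan-2-yl)methyl]phenyl 2,2-dimethylpropanoate
Conditions: MeI, K2CO3, acetone, reflux
Reagents that add atoms: iodomethane, CI
Why: Williamson ether synthesis on the only free phenol; the hindered aryl pivalate is stable to K2CO3 in acetone, so the oxygen born from CO (C4) is the one that is methylated.

Step 9
Reactants: 17 3-methoxy-5-[(2-undecyl-1,3-dioxolan-2-yl)methyl]phenyl 2,2-dimethylpropanoate
Product: 18 3-methoxy-5-[(2-undecyl-1,3-dioxolan-2-yl)methyl]phenol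
Conditions: NaOMe, MeOH, rt; then sat. aq. NH4Cl
Reagents that add atoms: none
Why: Methanolysis (transesterification) of an aryl ester by methoxide; phenoxide is a good leaving group, so the pivalate leaves as volatile methyl pivalate while the methyl ether and the ketal are untouched.

Step 10
Reactants: 18 3-methoxy-5-[(2-undecyl-1,3-dioxolan-2-yl)methyl]phenol
Product: 20 2-hydroxy-4-methoxy-6-[(2-undecyl-1,3-dioxolan-2-yl)methyl]benzaldehyde, via salicyl alcohol 19 (not isolated)
Conditions: MgCl2, Et3N, (CH2O)n, THF, reflux; then sat. aq. NH4Cl
Reagents that add atoms: formaldehyde (from paraformaldehyde), C=O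
Why: Magnesium-mediated ortho-formylation of a phenol (Casnati–Skattebøl reaction): the magnesium phenoxide delivers formaldehyde through a six-membered transition state only to a position ortho to oxygen, and hydride transfer from salicyl alcohol 19 to a second formaldehyde gives the aldehyde. Of the two ortho positions, C1 is para to the methoxy group and so the more nucleophilic, whereas C3 lies between two oxygen substituents; the basic medium leaves the ketal intact.

Step 11
Reactants: 20 2-hydroxy-4-methoxy-6-[(2-undecyl-1,3-dioxolan-2-yl)methyl]benzaldehyde
Product: 21 2-hydroxy-4-methoxy-6-[(2-undecyl-1,3-dioxolan-2-yl)methyl]benzoic acid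
Conditions: NaClO2, NaH2PO4, 2-methyl-2-butene (excess), t-BuOH/H2O, 0 °C to rt
Reagents that add atoms: sodium chlorite, [Na+].[O-]Cl=O
Why: Pinnick oxidation: chlorous acid adds to the aldehyde and fragments to the acid and HOCl, which 2-methyl-2-butene traps before it can chlorinate the electron-rich ring. The conditions are mild enough not to decarboxylate the salicylic acid, and partial opening of the ketal in the buffer would be harmless.

Step 12
Reactants: 21 2-hydroxy-4-methoxy-6-[(2-undecyl-1,3-dioxolan-2-yl)methyl]benzoic acid
Product: 22 2-hydroxy-4-methoxy-6-(2-oxotridecyl)benzoic acid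
Conditions: 1 M aq. HCl, THF, rt
Reagents that add atoms: water, O
Why: Acid-catalysed hydrolysis of a dialkyl ketone dioxolane, which is fast in dilute aqueous acid at room temperature; the large excess of water and the low temperature should keep the product as the open keto acid and disfavour dehydration to the isocoumarin and protodecarboxylation.

## Compound list

1 | 1-bromoundecane | CCCCCCCCCCCBr | starting material
2 | methyl 4-chloro-4-oxobutanoate | COC(=O)CCC(=O)Cl | starting material
3 | undecylmagnesium bromide | CCCCCCCCCCC[Mg]Br | intermediate (not isolated)
4 | methyl 4-oxopentadecanoate | CCCCCCCCCCCC(=O)CCC(=O)OC | intermediate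
5 | methyl 3-(2-undecyl-1,3-dioxolan-2-yl)propanoate | CCCCCCCCCCCC1(CCC(=O)OC)OCCO1 | intermediate
6 | 3-(2-undecyl-1,3-dioxolan-2-yl)propanal | CCCCCCCCCCCC1(CCC=O)OCCO1 | intermediate
7 | 2-[(2-undecyl-1,3-dioxolan-2-yl)methyl]prop-2-enal | CCCCCCCCCCCC1(CC(=C)C=O)OCCO1 | intermediate
8 | ethynylmagnesium bromide | C#C[Mg]Br | starting material
9 | 2-[(2-undecyl-1,3-dioxolan-2-yl)methyl]pent-1-en-4-yn-3-ol (racemic) | C=C(CC1(CCCCCCCCCCC)OCCO1)C(O)C#C | intermediate
10 | pivaloyl chloride (2,2-dimethylpropanoyl chloride) | CC(C)(C)C(Cl)=O | starting material
11 | 2-[(2-undecyl-1,3-dioxolan-2-yl)methyl]pent-1-en-4-yn-3-yl 2,2-dimethylpropanoate (racemic) | C=C(CC1(CCCCCCCCCCC)OCCO1)C(OC(=O)C(C)(C)C)C#C | intermediate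
12 | carbon monoxide | [C-]#[O+] | starting material
13 | rhodium carbene of (2E)-2-(2,2-dimethylpropanoyloxy)-4-[(2-undecyl-1,3-dioxolan-2-yl)methyl]penta-2,4-dien-1-ylidene (chloride and carbonyl ligands on rhodium not drawn) | [Rh]=C/C(OC(=O)C(C)(C)C)=C\C(=C)CC1(CCCCCCCCCCC)OCCO1 | intermediate (not isolated)
14 | (3E)-6-oxo-2-[(2-undecyl-1,3-dioxolan-2-yl)methyl]hexa-1,3,5-trien-4-yl 2,2-dimethylpropanoate | O=C=C/C(OC(=O)C(C)(C)C)=C\C(=C)CC1(CCCCCCCCCCC)OCCO1 | intermediate (not isolated)
15 | 3-oxo-5-[(2-undecyl-1,3-dioxolan-2-yl)methyl]cyclohexa-1,5-dien-1-yl 2,2-dimethylpropanoate | O=C1C=C(OC(=O)C(C)(C)C)C=C(CC2(CCCCCCCCCCC)OCCO2)C1 | intermediate (not isolated)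
16 | 3-hydroxy-5-[(2-undecyl-1,3-dioxolan-2-yl)methyl]phenyl 2,2-dimethylpropanoate | CC(C)(C)C(=O)Oc1cc(O)cc(CC2(CCCCCCCCCCC)OCCO2)c1 | intermediate
17 | 3-methoxy-5-[(2-undecyl-1,3-dioxolan-2-yl)methyl]phenyl 2,2-dimethylpropanoate | CC(C)(C)C(=O)Oc1cc(OC)cc(CC2(CCCCCCCCCCC)OCCO2)c1 | intermediate
18 | 3-methoxy-5-[(2-undecyl-1,3-dioxolan-2-yl)methyl]phenol | COc1cc(O)cc(CC2(CCCCCCCCCCC)OCCO2)c1 | intermediate
19 | 2-(hydroxymethyl)-5-methoxy-3-[(2-undecyl-1,3-dioxolan-2-yl)methyl]phenol | COc1cc(O)c(CO)c(CC2(CCCCCCCCCCC)OCCO2)c1 | intermediate (not isolated)
20 | 2-hydroxy-4-methoxy-6-[(2-undecyl-1,3-dioxolan-2-yl)methyl]benzaldehyde | COc1cc(O)c(C=O)c(CC2(CCCCCCCCCCC)OCCO2)c1 | intermediate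
21 | 2-hydroxy-4-methoxy-6-[(2-undecyl-1,3-dioxolan-2-yl)methyl]benzoic acid | COc1cc(O)c(C(=O)O)c(CC2(CCCCCCCCCCC)OCCO2)c1 | intermediate
22 | 2-hydroxy-4-methoxy-6-(2-oxotridecyl)benzoic acid | CCCCCCCCCCCC(=O)Cc1cc(OC)cc(O)c1C(=O)O | target

## Step count and least certain steps

Total step count: 12. Longest linear sequence: 12 steps, from 1 and 2 to 22; the route is linear, and 8, 10 and 12 are purchased.

**Step 7 (key step).** The acyloxy shift may go the 1,3-way (allylic or allenyl transposition of the pivalate), or the rhodium carbene may cyclize onto the alkene before it takes up CO (cyclopentenone formation). Both would divert material from the benzannulation; alkyne oligomerization at low CO pressure is a further loss. Fallback: the ring is bought instead of built, setting out from Grignard reagent 3. Commercial 2-(3,5-dimethoxyphenyl)acetic acid F1 would be converted with carbonyldiimidazole and N,O-dimethylhydroxylamine hydrochloride into the Weinreb amide 2-(3,5-dimethoxyphenyl)-N-methoxy-N-methylacetamide F2. Addition of 3 to F2 in THF at 0 °C should give 1-(3,5-dimethoxyphenyl)tridecan-2-one F3 through the stable magnesium chelate of the amide. Ketalization of F3 as in step 2 should give 2-[(3,5-dimethoxyphenyl)methyl]-2-undecyl-1,3-dioxolane F4. Mono-demethylation of the symmetric diether F4 with NaSEt in DMF at 130 °C, which should stop after one ether because the phenoxide formed deactivates the second ether toward thiolate, comes back to the route at phenol 18.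

**Step 10.** Formylation may be slow or poorly site-selective, because C1 is shielded by the neighbouring arm with its quaternary ketal carbon while C3, between the two oxygens, remains available to the magnesium phenoxide. Fallback: from 18, heating with magnesium methyl carbonate (MeOMgOCO2Me) in DMF at 120 °C, a Kolbe–Schmitt-type carboxylation through a magnesium chelate ortho to the hydroxyl, followed by brief cold acidification, should give acid 21 directly. This reagent is expected to carboxylate the position flanked by hydroxyl and alkyl and not the one between the two oxygens, as it does with 5-alkylresorcinols. This passes over steps 10 and 11; no compound outside the compound list arises, hence the entry F0.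

**Step 12.** The liberated ketone may close onto the carboxyl group and lose water, and prolonged acid exposure may cause protodecarboxylation of the electron-rich acid. Fallback: from 21, warm p-TsOH·H2O in toluene would remove the ketal and drive the material completely to 8-hydroxy-6-methoxy-3-undecyl-1H-isochromen-1-one F5, a stable neutral compound that can be purified. Opening of the enol lactone of F5 with aqueous KOH in ethanol at room temperature, then acidification to pH 3 at 0 °C with immediate extraction, should give 22.

**Step 11.** Ring chlorination by HOCl may compete if trapping is incomplete, and the hydrogen-bonded, electron-rich aldehyde may oxidize sluggishly. Fallback: from 20, acetylation (Ac2O, pyridine, DMAP) would give 2-formyl-5-methoxy-3-[(2-undecyl-1,3-dioxolan-2-yl)methyl]phenyl acetate F6, a less electron-rich aldehyde without the internal hydrogen bond. Pinnick oxidation of F6 would then give 2-(acetyloxy)-4-methoxy-6-[(2-undecyl-1,3-dioxolan-2-yl)methyl]benzoic acid F7. LiOH in aqueous THF at 0 °C followed by acidification to pH 4 would remove the acetate of F7 and rejoin the route at 21.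

**Step 3.** Over-reduction to the primary alcohol may occur if the aluminium hemiacetal collapses before the quench. Fallback: from 5, LiAlH4 in THF at 0 °C would reduce the ester fully to 3-(2-undecyl-1,3-dioxolan-2-yl)propan-1-ol F8, and Swern oxidation of F8 ((COCl)2, DMSO, Et3N, −78 °C) would return to the route at 6.

## Further compounds

F1 | step 7 | 2-(3,5-dimethoxyphenyl)acetic acid | COc1cc(CC(=O)O)cc(OC)c1
F2 | step 7 | 2-(3,5-dimethoxyphenyl)-N-methoxy-N-methylacetamide | COc1cc(CC(=O)N(C)OC)cc(OC)c1
F3 | step 7 | 1-(3,5-dimethoxyphenyl)tridecan-2-one | CCCCCCCCCCCC(=O)Cc1cc(OC)cc(OC)c1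
F4 | step 7 | 2-[(3,5-dimethoxyphenyl)methyl]-2-undecyl-1,3-dioxolane | CCCCCCCCCCCC1(Cc2cc(OC)cc(OC)c2)OCCO1
F0 | step 10 | none | none
F5 | step 12 | 8-hydroxy-6-methoxy-3-undecyl-1H-isochromen-1-one | CCCCCCCCCCCC1=Cc2cc(OC)cc(O)c2C(=O)O1
F6 | step 11 | 2-formyl-5-methoxy-3-[(2-undecyl-1,3-dioxolan-2-yl)methyl]phenyl acetate | COc1cc(OC(C)=O)c(C=O)c(CC2(CCCCCCCCCCC)OCCO2)c1
F7 | step 11 | 2-(acetyloxy)-4-methoxy-6-[(2-undecyl-1,3-dioxolan-2-yl)methyl]benzoic acid | COc1cc(OC(C)=O)c(C(=O)O)c(CC2(CCCCCCCCCCC)OCCO2)c1
F8 | step 3 | 3-(2-undecyl-1,3-dioxolan-2-yl)propan-1-ol | CCCCCCCCCCCC1(CCCO)OCCO1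
A1 | alternative 1 | methyl 2,4-dihydroxy-6-[(2-undecyl-1,3-dioxolan-2-yl)methyl]benzoate | COC(=O)c1c(O)cc(O)cc1CC1(CCCCCCCCCCC)OCCO1
A2 | alternative 1 | methyl 6-methyl-2-oxo-4-[(2-undecyl-1,3-dioxolan-2-yl)methyl]-2H-pyran-3-carboxylate | COC(=O)C1=C(CC2(CCCCCCCCCCC)OCCO2)C=C(C)OC1=O
A3 | alternative 2 | 6,8-dimethoxy-3-undecyl-1H-isochromen-1-one | CCCCCCCCCCCC1=Cc2cc(OC)cc(OC)c2C(=O)O1
A4 | alternative 2 | 2,4-dimethoxybenzoic acid | COc1ccc(C(=O)O)c(OC)c1
A5 | alternative 2 | 1-[dimethyl(oxo)-λ6-sulfanylidene]tridecan-2-one | CCCCCCCCCCCC(=O)C=S(C)(C)=O
A6 | alternative 3 | 7-hydroxy-2,2-dimethyl-5-[(2-undecyl-1,3-dioxolan-2-yl)methyl]-4H-1,3-benzodioxin-4-one | CCCCCCCCCCCC1(Cc2cc(O)cc3OC(C)(C)OC(=O)c23)OCCO1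
A7 | alternative 3 | 6-[2,4-dioxo-5-(2-undecyl-1,3-dioxolan-2-yl)pentyl]-2,2-dimethyl-4H-1,3-dioxin-4-one | CC1(C)OC(=O)C=C(CC(=O)CC(=O)CC2(CCCCCCCCCCC)OCCO2)O1
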